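**Strategy.** Each outer ring (B and C) is disconnected across C3'–C4' and C5'–C6'. C4' (OMe) and C5' (butyryl) are neighbours and come from one alkyne, 1-methoxyhex-1-yn-3-one, whereas C1', C2', C3' and C6' carry the pattern of a 2,6-dialkylated cyclohexane-1,3-dione enol ether. A twofold Alder–Rickert reaction (cycloaddition, then loss of ethylene) turns two alkylated silyloxycyclohexadienes hung on a protected phloroglucinol (ring A) into both hexasubstituted arenes at once, with the methoxyl already in place. The precursor is a tribenzyl phloroglucinol carrying two 4-benzyloxy-1-methyl-2-silyloxycyclohexa-1,3-dien-3-ylmethyl arms; ring A is butyrylated last.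

Key step: step 9

**Remarks on the chemistry**
- Numbering: ring A is the central ring (C1 carries the butyryl group of the target, C2/C4/C6 the oxygens, C3/C5 the methylene links). In rings B and C, C1' carries the methylene, C2' OH, C3' CH3, C4' OCH3, C5' butyryl and C6' OH.
- The dienyl arms must have their double bonds between the benzyloxy- and arylmethyl-bearing carbons and between the methyl- and silyloxy-bearing carbons (as a substituent: 2-benzyloxy-5-methyl-6-silyloxycyclohexa-1,5-dien-1-yl). Only this isomer has the two ring CH2 groups as a saturated bridge that can leave as ethylene.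
- The silyl group is tert-butyldimethylsilyl instead of trimethylsilyl, so that the twofold diene can be isolated and heated; the aryl silyl ethers are cleaved in the work-up of the key step.
- Assumption: the methylated bis-enone, the alkynol and the double cycloadduct are carried as stereoisomer mixtures. All of these stereocentres disappear, and the target is achiral.

**Route**

Step 1
Reactants: 1 phloroglucinol (benzene-1,3,5-triol)
Product: 3 2,4,6-trihydroxybenzene-1,3-dicarbaldehyde, via bis(iminium) dichloride 2 (not isolated)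
Conditions: POCl3 (2.2 equiv), DMF, EtOAc, 0 °C → rt; then H2O, 50 °C
Reagents that add atoms: N,N-dimethylformamide CN(C)C=O; water O
Why: Vilsmeier–Haack formylation: phloroglucinol is nucleophilic enough to take up two chloroiminium electrophiles, each formyl unit slows the next substitution, and about two equivalents of reagent should therefore stop at the dialdehyde once 2 is hydrolysed.

Step 2
Reactants: 3 2,4,6-trihydroxybenzene-1,3-dicarbaldehyde
Product: 4 2,4,6-tris(benzyloxy)benzene-1,3-dicarbaldehyde
Conditions: BnBr (3.6 equiv), K2CO3, DMF, 60 °C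
Reagents that add atoms: benzyl bromide BrCc1ccccc1
Why: Williamson ether synthesis: the three phenoxides are acyl-stabilised, which lowers the nucleophilicity of the free ring carbon and should direct benzyl bromide to oxygen, while DMF and heat overcome the hydrogen bonds to the formyl groups.

Step 3
Reactants: 4 2,4,6-tris(benzyloxy)benzene-1,3-dicarbaldehyde; 5 cyclohexane-1,3-dione
Product: 7 2,2'-{[2,4,6-tris(benzyloxy)-1,3-phenylene]bis(methylene)}bis(cyclohexane-1,3-dione), via bis(arylidene dione) Knoevenagel adduct 6 (not isolated)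
Conditions: 5 (2.2 equiv), Hantzsch ester (2.2 equiv), L-proline (20 mol%), CH2Cl2, rt
Reagents that add atoms: none
Why: Three-component reductive alkylation (Knoevenagel condensation, then conjugate transfer hydrogenation from the Hantzsch ester): each aldehyde condenses with the dione under proline catalysis and the highly electrophilic arylidene dione is reduced before it can take up a second dione, which should give clean mono-alkylation at C2 on both arms.

Step 4
Reactants: 7 2,2'-{[2,4,6-tris(benzyloxy)-1,3-phenylene]bis(methylene)}bis(cyclohexane-1,3-dione)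
Product: 8 2,2'-{[2,4,6-tris(benzyloxy)-1,3-phenylene]bis(methylene)}bis[3-(benzyloxy)cyclohex-2-en-1-one]
Conditions: BnOH (2.6 equiv), PPh3, DIAD, THF, 0 °C → rt
Reagents that add atoms: benzyl alcohol OCc1ccccc1
Why: Mitsunobu O-alkylation: the acidic enol of each 2-substituted 1,3-dione is a competent pronucleophile and, with C2 fully substituted and hindered, it should attack the benzyloxyphosphonium ion through oxygen under neutral conditions that spare the acid-sensitive trialkoxybenzyl links.

Step 5
Reactants: 8 2,2'-{[2,4,6-tris(benzyloxy)-1,3-phenylene]bis(methylene)}bis[3-(benzyloxy)cyclohex-2-en-1-one]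
Product: 10 2,2'-{[2,4,6-tris(benzyloxy)-1,3-phenylene]bis(methylene)}bis[3-(benzyloxy)-6-methylcyclohex-2-en-1-one] (mixture of diastereomers), via dilithium bis(dienolate) 9 (not isolated)
Conditions: LiN(iPr)2 (2.3 equiv), THF, −78 °C; MeI (2.5 equiv), −78 → −20 °C
Reagents that add atoms: iodomethane CI
Why: Stork–Danheiser α'-alkylation: LiN(iPr)2 removes the kinetically most acidic C6 proton of each vinylogous ester to give the cross-conjugated enolate, which iodomethane methylates on carbon; the two remote stereocentres form without control and are both erased in step 6.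

Step 6
Reactants: 10 2,2'-{[2,4,6-tris(benzyloxy)-1,3-phenylene]bis(methylene)}bis[3-(benzyloxy)-6-methylcyclohex-2-en-1-one]
Product: 12 1,3,5-tris(benzyloxy)-2,4-bis{[2-(benzyloxy)-6-(tert-butyldimethylsilyloxy)-5-methylcyclohexa-1,5-dien-1-yl]methyl}benzene, via dilithium bis(dienolate) 11 (not isolated)
Conditions: LiN(iPr)2 (2.4 equiv), THF, −78 °C; TBSOTf (2.6 equiv), −78 → 0 °C; Et3N-buffered work-up, basic alumina
Reagents that add atoms: tert-butyldimethylsilyl trifluoromethanesulfonate CC(C)(C)[Si](C)(C)OS(=O)(=O)C(F)(F)F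
Why: Kinetic enolate formation and O-silylation: the remaining tertiary C6 proton is removed in preference to the γ-protons at C4, and the hard silyl triflate traps the enolate on oxygen to give the cyclic 1-alkoxy-3-silyloxy diene.

Step 7
Reactants: 13 2-chloro-1,1-dimethoxyethane; 14 butanal
Product: 16 rac-1-methoxyhex-1-yn-3-ol, via lithium methoxyacetylide 15 (not isolated)
Conditions: Et2NH (3.3 equiv), n-BuLi (3.2 equiv), THF, 0 °C; 13, 0 °C → rt; then 14, −78 → 0 °C; H2O (neutral work-up)
Reagents that add atoms: none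
Why: Twofold β-elimination (of methanol and of HCl) by LiNEt2 gives the lithium alkynyl ether, which undergoes acetylide 1,2-addition to the aldehyde; the carbinol centre is racemic and is removed in step 8.

Step 8
Reactants: 16 rac-1-methoxyhex-1-yn-3-ol
Product: 17 1-methoxyhex-1-yn-3-one
Conditions: activated MnO2 (excess), CH2Cl2, rt; filtration
Reagents that add atoms: none
Why: MnO2 oxidation of a propargylic alcohol: the neutral heterogeneous oxidant should give the ynone without the acid that would trigger Meyer–Schuster rearrangement of the alkynyl ether.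

Step 9
Reactants: 12 1,3,5-tris(benzyloxy)-2,4-bis{[2-(benzyloxy)-6-(tert-butyldimethylsilyloxy)-5-methylcyclohexa-1,5-dien-1-yl]methyl}benzene; 17 1-methoxyhex-1-yn-3-one
Product: 20 1,1'-{[2,4,6-tris(benzyloxy)-1,3-phenylene]bis[methylene(2-benzyloxy-4-hydroxy-6-methoxy-5-methyl-3,1-phenylene)]}bis(butan-1-one), via double cycloadduct 18 (not isolated), via bis(aryl silyl ether) 19 (not isolated)
Conditions: 17 (5 equiv), 2,6-di-tert-butyl-4-methylphenol (cat.), toluene, sealed tube, 130–150 °C (loss of C2H4); concentrate; then Bu4NF, AcOH, THF, 0 °C → rt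
Reagents that add atoms: none
Why: Proposed new method: each 1-benzyloxy-3-silyloxy cyclohexadiene unit of 12 should add ynone 17 across its termini in a concerted but asynchronous (4+2) cycloaddition, the electron-rich methyl-bearing terminus bonding to the methoxy-bearing β-carbon of the ynone slightly ahead of the bond between the benzyloxy-bearing terminus and the acyl-bearing carbon, and the bicyclo[2.2.2]octa-2,5-diene 18 should then expel its saturated two-carbon bridge as ethylene in a thermal retro-(4+2) step driven by aromatisation. The closest known reaction type is the Alder–Rickert synthesis of phenols from 2-silyloxycyclohexa-1,3-dienes and acetylenic ketones or esters; what is new is a dienophile with a donor alkoxy group on its β-carbon, which should react more slowly but with the same polarity. Rings B and C are each closed by this intermolecular cycloaddition, which forms C3'–C4' and C5'–C6' suprafacially on the locked s-cis diene, and the cycloreversion leaves the six-membered ring as the arene. The bridgehead stereocentres of 18 are transient and none survives, so nothing has to be controlled there. The selectivity needed is regiochemical and is secured by matched polarisation: both oxygen donors of the diene raise the coefficient at the methylated terminus, the carbonyl group makes the methoxy-bearing alkyne carbon the electrophilic one, and the methyl alkynyl ether has no β-hydrogen and so cannot fragment to a ketene on heating. Buffered fluoride then cleaves the hindered aryl silyl ethers of 19 to the free C2' phenols.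

Step 10
Reactants: 20 1,1'-{[2,4,6-tris(benzyloxy)-1,3-phenylene]bis[methylene(2-benzyloxy-4-hydroxy-6-methoxy-5-methyl-3,1-phenylene)]}bis(butan-1-one)
Product: 21 1,1'-{(2,4,6-trihydroxy-1,3-phenylene)bis[methylene(2,4-dihydroxy-6-methoxy-5-methyl-3,1-phenylene)]}bis(butan-1-one) (de-butyryl Agrimol C)
Conditions: H2 (1 atm), 10% Pd/C, EtOAc/MeOH, rt; handled under argon
Reagents that add atoms: none
Why: Catalytic hydrogenolysis of the five aryl benzyl ethers; the hydrogen-bonded ortho-hydroxyaryl ketones and the diarylmethane links should not be reduced under one atmosphere of hydrogen at room temperature.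

Step 11
Reactants: 21 1,1'-{(2,4,6-trihydroxy-1,3-phenylene)bis[methylene(2,4-dihydroxy-6-methoxy-5-methyl-3,1-phenylene)]}bis(butan-1-one)
Product: 23 Agrimol C, via ketiminium chloride 22 (not isolated)
Conditions: PrCN, ZnCl2, HCl (gas), Et2O, 0 °C; then H2O, 90 °C
Reagents that add atoms: butanenitrile CCCC#N; water O
Why: Houben–Hoesch acylation (a Friedel–Crafts acylation by a nitrilium electrophile): C1 of ring A is the only unsubstituted aromatic carbon and lies in a free phloroglucinol ring, the classical substrate of this reaction, whereas rings B and C are fully substituted and deactivated by their acyl groups; the method avoids O-acylation and the cleavage of a methyl ether ortho to a ketone that AlCl3 can cause, and hot water hydrolyses the ketiminium salt to the ketone.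

**Compound list**

1 | phloroglucinol (benzene-1,3,5-triol) | Oc1cc(O)cc(O)c1 | starting material
2 | (2,4,6-trihydroxybenzene-1,3-diyl)bis(N,N-dimethylmethaniminium) dichloride | C[N+](C)=Cc1c(O)cc(O)c(C=[N+](C)C)c1O.[Cl-].[Cl-] | intermediate
3 | 2,4,6-trihydroxybenzene-1,3-dicarbaldehyde | O=Cc1c(O)cc(O)c(C=O)c1O | intermediate
4 | 2,4,6-tris(benzyloxy)benzene-1,3-dicarbaldehyde | O=Cc1c(OCc2ccccc2)cc(OCc2ccccc2)c(C=O)c1OCc1ccccc1 | intermediate
5 | cyclohexane-1,3-dione | O=C1CCCC(=O)C1 | starting material
6 | 2,2'-{[2,4,6-tris(benzyloxy)-1,3-phenylene]dimethanylylidene}bis(cyclohexane-1,3-dione) (shown with both arms at the Knoevenagel stage) | O=C1CCCC(=O)C1=Cc1c(OCc2ccccc2)cc(OCc2ccccc2)c(C=C2C(=O)CCCC2=O)c1OCc1ccccc1 | intermediate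
7 | 2,2'-{[2,4,6-tris(benzyloxy)-1,3-phenylene]bis(methylene)}bis(cyclohexane-1,3-dione) (drawn as the diketo form) | O=C1CCCC(=O)C1Cc1c(OCc2ccccc2)cc(OCc2ccccc2)c(CC2C(=O)CCCC2=O)c1OCc1ccccc1 | intermediate
8 | 2,2'-{[2,4,6-tris(benzyloxy)-1,3-phenylene]bis(methylene)}bis[3-(benzyloxy)cyclohex-2-en-1-one] | O=C1CCCC(OCc2ccccc2)=C1Cc1c(OCc2ccccc2)cc(OCc2ccccc2)c(CC2=C(OCc3ccccc3)CCCC2=O)c1OCc1ccccc1 | intermediate
9 | dilithium bis(dienolate) of 8 (each enone deprotonated at C6; drawn as monomeric O–Li) | [Li]OC1=CCCC(OCc2ccccc2)=C1Cc1c(OCc2ccccc2)cc(OCc2ccccc2)c(CC2=C(OCc3ccccc3)CCC=C2O[Li])c1OCc1ccccc1 | intermediate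
10 | 2,2'-{[2,4,6-tris(benzyloxy)-1,3-phenylene]bis(methylene)}bis[3-(benzyloxy)-6-methylcyclohex-2-en-1-one] (mixture of diastereomers, configuration at the two C6 centres not defined) | O=C1C(C)CCC(OCc2ccccc2)=C1Cc1c(OCc2ccccc2)cc(OCc2ccccc2)c(CC2=C(OCc3ccccc3)CCC(C)C2=O)c1OCc1ccccc1 | intermediate
11 | dilithium bis(dienolate) of 10 (drawn as monomeric O–Li) | [Li]OC1=C(C)CCC(OCc2ccccc2)=C1Cc1c(OCc2ccccc2)cc(OCc2ccccc2)c(CC2=C(OCc3ccccc3)CCC(C)=C2O[Li])c1OCc1ccccc1 | intermediate
12 | 1,3,5-tris(benzyloxy)-2,4-bis{[2-(benzyloxy)-6-(tert-butyldimethylsilyloxy)-5-methylcyclohexa-1,5-dien-1-yl]methyl}benzene | CC(C)(C)[Si](C)(C)OC1=C(C)CCC(OCc2ccccc2)=C1Cc1c(OCc2ccccc2)cc(OCc2ccccc2)c(CC2=C(OCc3ccccc3)CCC(C)=C2O[Si](C)(C)C(C)(C)C)c1OCc1ccccc1 | intermediate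
13 | 2-chloro-1,1-dimethoxyethane | COC(CCl)OC | starting material
14 | butanal | CCCC=O | starting material
15 | lithium methoxyacetylide | [Li]C#COC | intermediate
16 | rac-1-methoxyhex-1-yn-3-ol (racemic) | CCCC(O)C#COC | intermediate
17 | 1-methoxyhex-1-yn-3-one | CCCC(=O)C#COC | intermediate
18 | double cycloadduct: each arm a 3-butanoyl-4-benzyloxy-2-methoxy-1-methyl-6-(tert-butyldimethylsilyloxy)bicyclo[2.2.2]octa-2,5-dien-5-ylmethyl group on 1,3,5-tris(benzyloxy)benzene (mixture of stereoisomers, bridgehead configurations not defined) | c1(OCc2ccccc2)cc(OCc3ccccc3)c(CC5=C(O[Si](C)(C)C(C)(C)C)C6(C)CCC5(OCc7ccccc7)C(C(=O)CCC)=C6OC)c(OCc4ccccc4)c1CC5=C(O[Si](C)(C)C(C)(C)C)C6(C)CCC5(OCc7ccccc7)C(C(=O)CCC)=C6OC | intermediate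
19 | 1,1'-{[2,4,6-tris(benzyloxy)-1,3-phenylene]bis[methylene(2-benzyloxy-4-(tert-butyldimethylsilyloxy)-6-methoxy-5-methyl-3,1-phenylene)]}bis(butan-1-one) | c1(OCc2ccccc2)cc(OCc3ccccc3)c(Cc5c(O[Si](C)(C)C(C)(C)C)c(C)c(OC)c(C(=O)CCC)c5OCc6ccccc6)c(OCc4ccccc4)c1Cc5c(O[Si](C)(C)C(C)(C)C)c(C)c(OC)c(C(=O)CCC)c5OCc6ccccc6 | intermediate
20 | 1,1'-{[2,4,6-tris(benzyloxy)-1,3-phenylene]bis[methylene(2-benzyloxy-4-hydroxy-6-methoxy-5-methyl-3,1-phenylene)]}bis(butan-1-one) (pentabenzyl ether of de-butyryl Agrimol C) | c1(OCc2ccccc2)cc(OCc3ccccc3)c(Cc5c(O)c(C)c(OC)c(C(=O)CCC)c5OCc6ccccc6)c(OCc4ccccc4)c1Cc5c(O)c(C)c(OC)c(C(=O)CCC)c5OCc6ccccc6 | intermediate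
21 | 1,1'-{(2,4,6-trihydroxy-1,3-phenylene)bis[methylene(2,4-dihydroxy-6-methoxy-5-methyl-3,1-phenylene)]}bis(butan-1-one) (de-butyryl Agrimol C) | Oc1cc(O)c(Cc2c(O)c(C)c(OC)c(C(=O)CCC)c2O)c(O)c1Cc1c(O)c(C)c(OC)c(C(=O)CCC)c1O | intermediate
22 | ketiminium chloride of Agrimol C (ring A C1 bearing C(=NH2+)Pr) | CCCC(=[NH2+])c1c(O)c(Cc2c(O)c(C)c(OC)c(C(=O)CCC)c2O)c(O)c(Cc2c(O)c(C)c(OC)c(C(=O)CCC)c2O)c1O.[Cl-] | intermediate
23 | Agrimol C, 1,1'-{(5-butanoyl-2,4,6-trihydroxy-1,3-phenylene)bis[methylene(2,4-dihydroxy-6-methoxy-5-methyl-3,1-phenylene)]}bis(butan-1-one) (achiral) | CCCC(=O)c1c(O)c(Cc2c(O)c(C)c(OC)c(C(=O)CCC)c2O)c(O)c(Cc2c(O)c(C)c(OC)c(C(=O)CCC)c2O)c1O | target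

**Step count**

Total: 11 steps. Longest linear sequence: 9 steps (steps 1–6, 9, 10 and 11); steps 7 and 8 make the alkyne separately.

**Steps most likely to fail**

1. Step 9. The cycloaddition may be too slow with a donor-substituted alkyne on fully substituted dienes, so that thermal loss of the silyl groups or an open-chain Michael-type addition without ring closure takes over. The fallback uses known chemistry, gives up the cycloaddition and builds rings B and C from a preformed acylphenol; it sets out from 4 and comes back at 21.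
   - Reduction of 4 with NaBH4 in THF/MeOH should give [2,4,6-tris(benzyloxy)-1,3-phenylene]dimethanol F1.
   - Commercial 5-methoxybenzene-1,3-diol (COc1cc(O)cc(O)c1) is C-butyrylated (butanoyl chloride, AlCl3, CH2Cl2/PhNO2, 0 °C), and the major regioisomer 1-(2,4-dihydroxy-6-methoxyphenyl)butan-1-one F2 is separated.
   - Acid-catalysed Friedel–Crafts benzylation (cat. TsOH, CH2Cl2, 0 °C, excess of F2 to suppress self-condensation of the diol) should join both benzylic carbons of F1 to the carbon of F2 that lies between its two hydroxyls. This gives 1,1'-{[2,4,6-tris(benzyloxy)-1,3-phenylene]bis[methylene(2,4-dihydroxy-6-methoxy-3,1-phenylene)]}bis(butan-1-one) F3, whose outer rings still lack the C3' methyl groups.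
   - Nuclear C-methylation of the single free position of each outer ring (MeI, NaOMe, MeOH; ring A is inert as its tribenzyl ether) should give 1,1'-{[2,4,6-tris(benzyloxy)-1,3-phenylene]bis[methylene(2,4-dihydroxy-6-methoxy-5-methyl-3,1-phenylene)]}bis(butan-1-one) F4.
   - Hydrogenolysis (H2, Pd/C) of the three benzyl ethers returns to 21.
   - The bridge is made before the methyl group because electrophiles enter F2 between its two hydroxyls first.

2. Step 11. The electron-rich diarylmethane links of the free heptaphenol may undergo acid-promoted heterolysis (loss or scrambling of an outer ring) before acylation is complete, and the free dialkylphloroglucinol ring may be oxidised by air. The fallback acylates before any phenol is set free; it sets out from 19 and comes back at 23.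
   - 19 is isolated after the thermal stage of step 9, with the fluoride treatment omitted.
   - Mixed-anhydride Friedel–Crafts acylation (butanoic acid, trifluoroacetic anhydride, CH2Cl2, 0 °C → rt) at the only free position of the trialkoxybenzene ring A should give 1,1'-{[5-butanoyl-2,4,6-tris(benzyloxy)-1,3-phenylene]bis[methylene(2-benzyloxy-4-(tert-butyldimethylsilyloxy)-6-methoxy-5-methyl-3,1-phenylene)]}bis(butan-1-one) F5.
   - Bu4NF/AcOH in THF then gives 1,1'-{[5-butanoyl-2,4,6-tris(benzyloxy)-1,3-phenylene]bis[methylene(2-benzyloxy-4-hydroxy-6-methoxy-5-methyl-3,1-phenylene)]}bis(butan-1-one) F6.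
   - Hydrogenolysis (H2, Pd/C, EtOAc/MeOH) of the five benzyl ethers gives 23 directly.

3. Step 4. The ambident dione may be alkylated at carbon instead of oxygen, or the Mitsunobu reaction may stall on the hindered enol. The fallback introduces the oxygen substituent as a nucleophile, so that C-alkylation is not possible; it sets out from 7 and comes back at 8.
   - Appel-type deoxychlorination (PPh3, CCl4, MeCN, rt) should convert both enolised diones into the β-chloroenones, giving 2,2'-{[2,4,6-tris(benzyloxy)-1,3-phenylene]bis(methylene)}bis(3-chlorocyclohex-2-en-1-one) F7.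
   - Addition–elimination of sodium benzyloxide (BnONa, BnOH/THF, 0 °C) on the two vinylogous acid chlorides gives 8.

**Further compounds**

F1 | step 9 | [2,4,6-tris(benzyloxy)-1,3-phenylene]dimethanol | OCc1c(OCc2ccccc2)cc(OCc2ccccc2)c(CO)c1OCc1ccccc1
F2 | step 9 | 1-(2,4-dihydroxy-6-methoxyphenyl)butan-1-one | CCCC(=O)c1c(O)cc(O)cc1OC
F3 | step 9 | 1,1'-{[2,4,6-tris(benzyloxy)-1,3-phenylene]bis[methylene(2,4-dihydroxy-6-methoxy-3,1-phenylene)]}bis(butan-1-one) | c1(OCc2ccccc2)cc(OCc2ccccc2)c(Cc2c(O)cc(OC)c(C(=O)CCC)c2O)c(OCc2ccccc2)c1Cc1c(O)cc(OC)c(C(=O)CCC)c1O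
F4 | step 9 | 1,1'-{[2,4,6-tris(benzyloxy)-1,3-phenylene]bis[methylene(2,4-dihydroxy-6-methoxy-5-methyl-3,1-phenylene)]}bis(butan-1-one) | c1(OCc2ccccc2)cc(OCc2ccccc2)c(Cc2c(O)c(C)c(OC)c(C(=O)CCC)c2O)c(OCc2ccccc2)c1Cc1c(O)c(C)c(OC)c(C(=O)CCC)c1O
F5 | step 11 | 1,1'-{[5-butanoyl-2,4,6-tris(benzyloxy)-1,3-phenylene]bis[methylene(2-benzyloxy-4-(tert-butyldimethylsilyloxy)-6-methoxy-5-methyl-3,1-phenylene)]}bis(butan-1-one) | CCCC(=O)c1c(OCc2ccccc2)c(Cc2c(O[Si](C)(C)C(C)(C)C)c(C)c(OC)c(C(=O)CCC)c2OCc2ccccc2)c(OCc2ccccc2)c(Cc2c(O[Si](C)(C)C(C)(C)C)c(C)c(OC)c(C(=O)CCC)c2OCc2ccccc2)c1OCc1ccccc1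
F6 | step 11 | 1,1'-{[5-butanoyl-2,4,6-tris(benzyloxy)-1,3-phenylene]bis[methylene(2-benzyloxy-4-hydroxy-6-methoxy-5-methyl-3,1-phenylene)]}bis(butan-1-one) | CCCC(=O)c1c(OCc2ccccc2)c(Cc2c(O)c(C)c(OC)c(C(=O)CCC)c2OCc2ccccc2)c(OCc2ccccc2)c(Cc2c(O)c(C)c(OC)c(C(=O)CCC)c2OCc2ccccc2)c1OCc1ccccc1
F7 | step 4 | 2,2'-{[2,4,6-tris(benzyloxy)-1,3-phenylene]bis(methylene)}bis(3-chlorocyclohex-2-en-1-one) | O=C1CCCC(Cl)=C1Cc1c(OCc2ccccc2)cc(OCc2ccccc2)c(CC2=C(Cl)CCCC2=O)c1OCc1ccccc1
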